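All runs come from a simulation for substances that don't exist, and the scatter is random.

- I decide to watch two left fractions, not the substrate.

| setting | larch | flask |
|---|---|---|
| substrate | 1.2 M | 1.2 M |
| first nucleophile | 1 equiv | 0.700 equiv |
| second nucleophile | 0.70 equiv | 0.700 equiv |
| capture agent | 1.2 M | 1.20 M |
| remark | run made earlier |  |
| time |  | 20 min |

larch run (percent of the substrate charged)

| time / min | trapped intermediate / % | other capture product / % | open intermediate / % | target / % | substrate / % |
|---|---|---|---|---|---|
| 0.250 | 1.9 | 1.7 | 0.6 | 1.1 | 96.9 |
| 0.833 | 0.1 | 4.9 | 1.3 | 4.9 | 91.5 |
| 1.33 | 0.4 | 9.9 | 2.1 | 7.1 | 84.7 |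
| 2.00 | 2.1 | 11.3 | 0 | 8.9 | 78.4 |
| 3.00 | 0.8 | 16.1 | 1.3 | 12.3 | 69.5 |
| 4.00 | 2.2 | 21.5 | 0.5 | 16.5 | 58.8 |

(scatter of a reading: 1 percentage point)

- the largest share of what was charged as substrate, at 20 min belongs to (open intermediate / substrate / target / trapped intermediate / other capture product)
- the largest share itself, whichever of these holds it, in percent of the substrate charged



- The larch run looks wrong at its last reading: other capture product stands at 21.5%, above target at 16.5%, yet second nucleophile is charged at 0.70 equiv against 1 equiv of first nucleophile.
- Fractions of own charge clear this. By these readings, with each product taken to use one nucleophile, the larch run's second nucleophile has lost 30.7% and its first nucleophile 16.5%.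
- My rule, for two nucleophiles competing for one intermediate in one flask: the left fraction of second nucleophile equals the left fraction of first nucleophile raised to a power s, the selectivity factor, 2.03, read from those readings.
- In the flask I take substrate as first-order, so 7.03% remains at 20 min. I hold the two products together at their share of the substrate lost in the larch run, 92.2%, which gives them 85.8% of the substrate charged.
- My first split, s to one, gives other capture product 57.5%, so the flask's first nucleophile keeps 59.6%.
- That breaks the rule, so I go round twice, averaging each time: first nucleophile keeps 77.5% minus second's left fraction, giving 51.1%, then 51.5%.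
- For the flask at 20 min I commit to other capture product at 51.8%, target at 33.9%.
- The forecast says other capture product holds most, at 38%, range 33% to 46%, holding of first nucleophile “I assume it is consumed”.
- The flask gives other capture product at 51.7%, target 35.2%.

    first nucleophile + open intermediate → target (k = 0.130 L mol⁻¹ s⁻¹)
    open intermediate + capture agent → trapped intermediate (k = 0.00930 L mol⁻¹ s⁻¹)
    second nucleophile + open intermediate → other capture product (k = 0.250 L mol⁻¹ s⁻¹)
    substrate → open intermediate (k = 0.00210 s⁻¹)

- In the flask, open intermediate goes to other capture product 1.5 times as fast as to target at 4.89 min, and 1.0 times at 20.0 min. My s times the flask's left fractions of second over first nucleophile at 20.0 min, 26.1% over 49.7%, gives 1.07.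
- In the neighbour flask with 0.420 equiv of second nucleophile, I keep the two products together at 85.8%. My rule gives other capture product 38.5% after a rough round, which leaves target 47.3%, the larger of the two. That neighbour flask ends with target ahead at 47.0%, and other capture product at 37.0%.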